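**Retrosynthetic overview**

1. The four aldehydes are unmasked last: each 2-ethylidene-1,5-dial side chain is the periodate-opened form of a cis-cyclopentane-1,2-diol, so the target goes back to a bis-ester carrying three acetonides.
2. The two ester bonds are cut next (Mitsunobu coupling, with inversion at the ring carbinol) to a core diol and two equivalents of one chiral-pool acid. The acid comes from (3aR,6aR)-2,2-dimethyl-3a,6a-dihydro-4H-cyclopenta[d][1,3]dioxol-4-one by hydrogenation, enolate alkylation, Wittig ethylidenation and saponification.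
3. Core diol ⇐ all-trans hydroxy ketone ⇐ 2-silylcyclopent-2-enone (hydride reduction; dissolving-metal reduction with desilylation).
4. Key disconnection: the cyclopentenone ⇐ 3-methylfuran-2(5H)-one + a silylated dioxanyl alkyne by a nickel-catalysed enantioselective reductive [3+2] cycloaddition. It forms C3–C4 and then closes the ring at C1–C5 (cyclopentane locants: C1 carbinol, C2 CH3, C3 CH2O, C4 branch, C5 CH2). Enabling feature: the segment O–CH2–C3–C2(CH3)–C1(O) is a γ-hydroxy acid, i.e. the opened ring (O1, C2, C3, C4, C5) of an α-methylbutenolide whose carbonyl carbon becomes C1, and C4–C5 with its branch is a two-carbon alkyne unit.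
5. Ring order: the cyclopentane is the only ring that is built (step 4, as the lactone ring opens); the two side-chain cyclopentanes come from the chiral pool and are opened in the last step.

Key step: step 4

Remark on the chemistry: the SMILES is read as a (1R,2R,3S,4R)-cyclopentane whose neighbouring substituents are all trans (the thermodynamically preferred arrangement), with two (3S,4E) side chains; the three starting materials are taken as commercial.

**Route**

Step 1
Reactants: 1 (2,2-dimethyl-1,3-dioxan-5-yl)methanol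
Product: 2 2,2-dimethyl-1,3-dioxane-5-carbaldehyde
Conditions: TEMPO (10 mol %), PhI(OAc)2 (1.1 equiv), CH2Cl2, rt
Reagents that add atoms: none
Why: TEMPO-catalysed (oxoammonium) alcohol oxidation stops at the aldehyde under non-basic conditions, which avoids β-elimination of the β,β′-dialkoxy aldehyde and leaves the ketal intact.

Step 2
Reactants: 2 2,2-dimethyl-1,3-dioxane-5-carbaldehyde
Product: 3 5-ethynyl-2,2-dimethyl-1,3-dioxane
Conditions: dimethyl (1-diazo-2-oxopropyl)phosphonate (1.2 equiv), K2CO3 (2 equiv), MeOH, 0 °C to rt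
Reagents that add atoms: dimethyl (1-diazo-2-oxopropyl)phosphonate, COP(=O)(OC)C(=[N+]=[N-])C(C)=O
Why: The Ohira–Bestmann variant of the Seyferth–Gilbert homologation converts the aldehyde into the terminal alkyne through a diazoalkene and 1,2-shift under mild carbonate conditions that the ketal tolerates.

Step 3
Reactants: 3 5-ethynyl-2,2-dimethyl-1,3-dioxane
Product: 5 [(2,2-dimethyl-1,3-dioxan-5-yl)ethynyl]trimethylsilane, via lithium acetylide 4 (not isolated)
Conditions: n-BuLi (1.05 equiv), THF, −78 °C; then Me3SiCl (1.2 equiv), −78 °C to rt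
Reagents that add atoms: chlorotrimethylsilane, C[Si](C)(C)Cl
Why: Deprotonation of the terminal alkyne and C-silylation of the acetylide install the silyl group that later fixes the orientation of the alkyne in the nickel-mediated coupling.

Step 4
Reactants: 5 [(2,2-dimethyl-1,3-dioxan-5-yl)ethynyl]trimethylsilane; 6 3-methylfuran-2(5H)-one
Product: 8 (4R,5R)-3-(2,2-dimethyl-1,3-dioxan-5-yl)-4-(hydroxymethyl)-5-methyl-2-(trimethylsilyl)cyclopent-2-en-1-one, via oxanickelacycle 7 (not isolated)
Conditions: Ni(cod)2 (10 mol %), chiral monophosphine L* (20 mol %; neomenthyldiphenylphosphine type, antipode selected for 4R), Et3B (3 equiv), MeOH/THF 1:8, 50 °C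
Reagents that add atoms: none
Why: Proposed new method: zerovalent nickel bearing the chiral monophosphine binds butenolide 6 and alkyne 5 and couples them oxidatively to oxanickelacycle 7 (bond between the lactone β-carbon and the dioxanyl-bearing alkyne carbon), methanol protonates the nickel enolate carbon, and the alkenyl–nickel carbon then attacks the lactone carbonyl (directly, or after β-alkoxide elimination to an alkenyl ketene), so that the carbocycle closes as the lactone C–O bond breaks and releases the hydroxymethyl group, while Et3B returns divalent nickel to the zerovalent state by ethyl transfer and β-hydride elimination. The closest known reaction type is the nickel-catalysed reductive [3+2] cycloaddition of acyclic α,β-unsaturated esters with alkynes to cyclopent-2-enones, and the closest known source of asymmetry is the enantioselective nickel-catalysed reductive coupling of alkynes with aldehydes under chiral monophosphines; new here are the lactone as the enoate partner and ligand control of the butenolide face. The one ring that forms, the cyclopentenone, closes in a 5-exo-trig addition of the silyl-bearing alkenyl carbon to the ester carbonyl, which becomes the ring ketone. The stereocentre at C4 of 8 (the former butenolide β-carbon) is set in the enantio-determining oxidative cyclisation by the chiral ligand, whose antipode is chosen to give 4R, whereas the methyl-bearing C5 arises by enolate protonation and is equilibrated in step 5. The step needs regiocontrol of alkyne insertion, secured by the trimethylsilyl group, which stays on the nickel-bound carbon so that the dioxanyl-bearing carbon forms the first C–C bond, and it needs ring closure to outrun protonation of the alkenylnickel, which the close and electrophilic γ-lactone carbonyl should favour.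

Step 5
Reactants: 8 (4R,5R)-3-(2,2-dimethyl-1,3-dioxan-5-yl)-4-(hydroxymethyl)-5-methyl-2-(trimethylsilyl)cyclopent-2-en-1-one
Product: 10 (2R,3S,4R)-4-(2,2-dimethyl-1,3-dioxan-5-yl)-3-(hydroxymethyl)-2-methylcyclopentan-1-one, via α-silyl ketone 9 (not isolated)
Conditions: Li (4 equiv), NH3(l)/THF, t-BuOH (1 equiv), −78 °C; NH4Cl; then K2CO3 (0.5 equiv), MeOH, rt
Reagents that add atoms: none
Why: Dissolving-metal (Birch-type) conjugate reduction gives the α-silyl enolate after protonation of the β-carbanion on the face of the neighbouring lithium alkoxymethyl group, which places the dioxanyl group trans to it (also the thermodynamic outcome), and the carbonate/methanol treatment then cleaves the labile α-silyl ketone (protodesilylation) and equilibrates the methyl-bearing centre to the all-trans ketone.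

Step 6
Reactants: 10 (2R,3S,4R)-4-(2,2-dimethyl-1,3-dioxan-5-yl)-3-(hydroxymethyl)-2-methylcyclopentan-1-one
Product: 11 (1S,2R,3S,4R)-4-(2,2-dimethyl-1,3-dioxan-5-yl)-3-(hydroxymethyl)-2-methylcyclopentan-1-ol
Conditions: LiBH(s-Bu)3 (2.5 equiv), THF, −78 °C; then H2O
Reagents that add atoms: none
Why: Reduction with the bulky trialkylborohydride should occur from the ring face opposite the adjacent methyl group (steric approach control), giving the 1,2-cis alcohol (1S) that the inverting esterification of step 11 requires.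

Step 7
Reactants: 12 (3aR,6aR)-2,2-dimethyl-3a,6a-dihydro-4H-cyclopenta[d][1,3]dioxol-4-one
Product: 13 (3aR,6aR)-2,2-dimethyltetrahydro-4H-cyclopenta[d][1,3]dioxol-4-one
Conditions: H2 (1 atm), 10% Pd/C, EtOAc, rt
Reagents that add atoms: none
Why: Catalytic hydrogenation saturates the enone C=C without touching the two chiral-pool stereocentres.

Step 8
Reactants: 13 (3aR,6aR)-2,2-dimethyltetrahydro-4H-cyclopenta[d][1,3]dioxol-4-one
Product: 15 methyl 2-[(3aR,5S,6aR)-2,2-dimethyl-4-oxotetrahydro-4H-cyclopenta[d][1,3]dioxol-5-yl]acetate, via lithium enolate 14 (not isolated)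
Conditions: LiN(i-Pr)2 (1.05 equiv), THF, −78 °C; then BrCH2CO2Me (1.2 equiv), −78 to −40 °C
Reagents that add atoms: methyl bromoacetate, COC(=O)CBr
Why: Kinetic deprotonation takes place at the unsubstituted α′-CH2 rather than at the oxygen-bearing ring-fusion carbon, and enolate alkylation occurs on the convex face of the cis-fused bicycle, anti to the dioxolane, which sets the future (S) centre of the side chain.

Step 9
Reactants: 15 methyl 2-[(3aR,5S,6aR)-2,2-dimethyl-4-oxotetrahydro-4H-cyclopenta[d][1,3]dioxol-5-yl]acetate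
Product: 16 methyl 2-[(3aS,4E,5S,6aR)-4-ethylidene-2,2-dimethyltetrahydro-4H-cyclopenta[d][1,3]dioxol-5-yl]acetate
Conditions: EtPPh3Br (1.5 equiv), KOt-Bu (1.4 equiv), THF, 0 °C to rt
Reagents that add atoms: ethyltriphenylphosphonium bromide, CC[P+](c1ccccc1)(c1ccccc1)c1ccccc1.[Br-]
Why: Wittig olefination with the non-stabilised ylide turns the ketone into the exocyclic ethylidene, the (E)-isomer with the methyl group turned away from the ring-fusion C–O bond being expected as the main product and the (Z)-isomer being removable by chromatography.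

Step 10
Reactants: 16 methyl 2-[(3aS,4E,5S,6aR)-4-ethylidene-2,2-dimethyltetrahydro-4H-cyclopenta[d][1,3]dioxol-5-yl]acetate
Product: 17 2-[(3aS,4E,5S,6aR)-4-ethylidene-2,2-dimethyltetrahydro-4H-cyclopenta[d][1,3]dioxol-5-yl]acetic acid
Conditions: LiOH (3 equiv), THF/MeOH/H2O, 0 °C to rt; then 0.5 M HCl to pH 4, 0 °C
Reagents that add atoms: lithium hydroxide, [Li+].[OH-]
Why: Ester saponification frees the acid while the ketal and the unconjugated alkene are inert to hydroxide.

Step 11
Reactants: 11 (1S,2R,3S,4R)-4-(2,2-dimethyl-1,3-dioxan-5-yl)-3-(hydroxymethyl)-2-methylcyclopentan-1-ol; 17 2-[(3aS,4E,5S,6aR)-4-ethylidene-2,2-dimethyltetrahydro-4H-cyclopenta[d][1,3]dioxol-5-yl]acetic acid (2.5 equiv)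
Product: 18 bis-ester: (1R,2R,3S,4R)-4-(2,2-dimethyl-1,3-dioxan-5-yl)-2-methylcyclopentane acylated at O-1 and at the 3-CH2O group by the acyl group of 17
Conditions: PPh3 (3 equiv), DIAD (3 equiv), THF, 0 °C to rt
Reagents that add atoms: none
Why: In this Mitsunobu esterification the primary alcohol is acylated first and the secondary oxyphosphonium ion is then displaced by the carboxylate in an SN2 reaction, so that C1 is inverted from S to the required R while both side chains are attached.

Step 12
Reactants: 18 bis-ester with three acetonides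
Product: 19 hexaol: (1R,2R,3S,4R)-4-(1,3-dihydroxypropan-2-yl)-2-methylcyclopentane bearing at O-1 and at the 3-CH2O group a 2-[(1S,2E,3S,4R)-2-ethylidene-3,4-dihydroxycyclopentyl]acetyl group
Conditions: AcOH/H2O 4:1, 45 °C
Reagents that add atoms: none
Why: Acid-catalysed ketal hydrolysis removes the 1,3-dioxane and both cis-fused dioxolane acetonides under conditions too mild to cleave the aliphatic esters or to ionise the allylic alcohols.

Step 13
Reactants: 19 hexaol
Product: 20 (1R,2R,3S,4R)-4-(1,3-dihydroxypropan-2-yl)-2-methyl-3-({[(3S,4E)-4-formyl-3-(2-oxoethyl)hex-4-enoyl]oxy}methyl)cyclopentyl (3S,4E)-4-formyl-3-(2-oxoethyl)hex-4-enoate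
Conditions: NaIO4 (2.5 equiv), THF/H2O 2:1, 0 °C to rt
Reagents that add atoms: none
Why: Periodate glycol cleavage (Malaprade reaction) opens each cis-cyclopentane-1,2-diol to a 1,5-dialdehyde, the allylic carbinol becoming the (E)-enal, while the 1,3-diol, the esters and all stereocentres are untouched.

**Compound list**

1 | (2,2-dimethyl-1,3-dioxan-5-yl)methanol | CC1(C)OCC(CO)CO1 | starting material
2 | 2,2-dimethyl-1,3-dioxane-5-carbaldehyde | CC1(C)OCC(C=O)CO1 | intermediate
3 | 5-ethynyl-2,2-dimethyl-1,3-dioxane | CC1(C)OCC(C#C)CO1 | intermediate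
4 | lithium acetylide of 3 | [Li]C#CC1COC(C)(C)OC1 | intermediate
5 | [(2,2-dimethyl-1,3-dioxan-5-yl)ethynyl]trimethylsilane | C[Si](C)(C)C#CC1COC(C)(C)OC1 | intermediate
6 | 3-methylfuran-2(5H)-one | CC1=CCOC1=O | starting material
7 | oxanickelacycle (nickel bound to the lactone enolate oxygen and to the silyl-bearing alkenyl carbon; phosphine on nickel omitted) | CC1=C2O[Ni]C([Si](C)(C)C)=C(C3COC(C)(C)OC3)[C@@H]1CO2 | intermediate
8 | (4R,5R)-3-(2,2-dimethyl-1,3-dioxan-5-yl)-4-(hydroxymethyl)-5-methyl-2-(trimethylsilyl)cyclopent-2-en-1-one | OC[C@@H]1[C@@H](C)C(=O)C([Si](C)(C)C)=C1C2COC(C)(C)OC2 | intermediate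
9 | (2R,3R,4R)-4-(2,2-dimethyl-1,3-dioxan-5-yl)-3-(hydroxymethyl)-2-methyl-5-(trimethylsilyl)cyclopentan-1-one (both C5 epimers) | OC[C@@H]1[C@@H](C)C(=O)C([Si](C)(C)C)[C@H]1C2COC(C)(C)OC2 | intermediate
10 | (2R,3S,4R)-4-(2,2-dimethyl-1,3-dioxan-5-yl)-3-(hydroxymethyl)-2-methylcyclopentan-1-one | OC[C@@H]1[C@@H](C)C(=O)C[C@H]1C2COC(C)(C)OC2 | intermediate
11 | (1S,2R,3S,4R)-4-(2,2-dimethyl-1,3-dioxan-5-yl)-3-(hydroxymethyl)-2-methylcyclopentan-1-ol | OC[C@@H]1[C@@H](C)[C@@H](O)C[C@H]1C2COC(C)(C)OC2 | intermediate
12 | (3aR,6aR)-2,2-dimethyl-3a,6a-dihydro-4H-cyclopenta[d][1,3]dioxol-4-one | O=C1C=C[C@H]2OC(C)(C)O[C@@H]12 | starting material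
13 | (3aR,6aR)-2,2-dimethyltetrahydro-4H-cyclopenta[d][1,3]dioxol-4-one | O=C1CC[C@H]2OC(C)(C)O[C@@H]12 | intermediate
14 | lithium enolate of 13 (C4=C5 enolate) | [Li]OC1=CC[C@H]2OC(C)(C)O[C@@H]12 | intermediate
15 | methyl 2-[(3aR,5S,6aR)-2,2-dimethyl-4-oxotetrahydro-4H-cyclopenta[d][1,3]dioxol-5-yl]acetate | O=C1[C@H](CC(=O)OC)C[C@H]2OC(C)(C)O[C@@H]12 | intermediate
16 | methyl 2-[(3aS,4E,5S,6aR)-4-ethylidene-2,2-dimethyltetrahydro-4H-cyclopenta[d][1,3]dioxol-5-yl]acetate | C/C=C1\[C@H](CC(=O)OC)C[C@H]2OC(C)(C)O[C@@H]12 | intermediate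
17 | 2-[(3aS,4E,5S,6aR)-4-ethylidene-2,2-dimethyltetrahydro-4H-cyclopenta[d][1,3]dioxol-5-yl]acetic acid | C/C=C1\[C@H](CC(=O)O)C[C@H]2OC(C)(C)O[C@@H]12 | intermediate
18 | bis-ester of the (1R,2R,3S,4R)-core diol with two molecules of 17 (three acetonides) | C/C=C1\[C@H](CC(=O)OC[C@@H]2[C@@H](C)[C@H](OC(=O)C[C@@H]3C[C@H]4OC(C)(C)O[C@H]4/C3=C/C)C[C@H]2C5COC(C)(C)OC5)C[C@H]6OC(C)(C)O[C@@H]16 | intermediate
19 | hexaol: 18 without its three acetonides | C/C=C1\[C@H](CC(=O)OC[C@@H]2[C@@H](C)[C@H](OC(=O)C[C@@H]3C[C@@H](O)[C@@H](O)/C3=C/C)C[C@H]2C(CO)CO)C[C@@H](O)[C@H]1O | intermediate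
20 | (1R,2R,3S,4R)-4-(1,3-dihydroxypropan-2-yl)-2-methyl-3-({[(3S,4E)-4-formyl-3-(2-oxoethyl)hex-4-enoyl]oxy}methyl)cyclopentyl (3S,4E)-4-formyl-3-(2-oxoethyl)hex-4-enoate | C/C=C(/C=O)[C@@H](CC=O)CC(=O)OC[C@@H]1[C@@H](C)[C@H](OC(=O)C[C@H](CC=O)/C(C=O)=C\C)C[C@H]1C(CO)CO | target

**Step count and risks**

Total step count: 13. Longest linear sequence: 9 steps (steps 1–6, then 11–13); the acid (steps 7–10) is made in parallel.

Steps most likely to fail:

1. Step 4 (Proposed new method). What may go wrong: protonation of the alkenylnickel intermediate before it reaches the lactone carbonyl (reductive coupling without ring closure), alkyne insertion with the opposite orientation, or weak ligand control over the butenolide face. Fallback with known chemistry, setting out from 3 and coming back at 10: Markovnikov hydroalumination of 3 (i-Bu2AlH, Ni(dppp)Cl2 cat., THF) and trapping with 2-methoxy-4,4,5,5-tetramethyl-1,3,2-dioxaborolane should give the internal alkenylboronate F1. Rhodium-catalysed asymmetric conjugate addition of F1 to commercial furan-2(5H)-one (Rh(acac)(C2H4)2, BINAP antipode chosen for 4R, dioxane/H2O) gives the β-alkenyl lactone F2. Methylation of its enolate (LiN(i-Pr)2, MeI) gives the 3,4-trans methyl lactone F3, whose methyl-bearing centre is corrected at the end. Ring opening with MeNH(OMe)·HCl/AlMe3 gives the hydroxy N-methoxy-N-methylamide F4, which is silylated at once (t-BuMe2SiCl, imidazole) to the silyl ether F5 and reduced (i-Bu2AlH, −78 °C) to the 4-pentenal F6. Intramolecular alkene hydroacylation with a cationic rhodium diphosphine catalyst ([Rh(dppe)(nbd)]BF4 activated with H2, CH2Cl2) closes the same ring bond, the acyl carbon adding to the terminal alkene carbon and the new ring stereocentre forming trans to the neighbouring silyloxymethyl group, to give the cyclopentanone F7. Bu4NF and then K2CO3/MeOH remove the silyl ether and equilibrate the methyl centre, which brings the route back at 10 (steps 4 and 5 are bypassed).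

2. Step 11. What may go wrong: slow SN2 displacement at the hindered secondary oxyphosphonium ion, with elimination to the cyclopentene or etherification by the still free primary hydroxyl competing. Fallback, setting out from 11 and coming back at 18: the inversion is separated from the acylation. Mitsunobu reaction of 11 with the small, more acidic 4-nitrobenzoic acid gives the bis(4-nitrobenzoate) F8; methanolysis (K2CO3, MeOH) gives the (1R)-diol F9; carbodiimide esterification (EDC·HCl, DMAP, CH2Cl2) of F9 with 17, which proceeds with retention, gives 18.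

3. Step 5. What may go wrong: protonation of the β-carbon from the wrong face, over-reduction of the ketone, or silyl migration under electron-transfer conditions. Fallback, setting out from 8 and coming back at 10: electron transfer is replaced by alkoxide-directed hydride delivery. NaAlH2(OCH2CH2OMe)2 (THF, −40 °C) binds the primary alkoxide and should deliver hydride intramolecularly to the β-carbon on the hydroxymethyl face, giving the same α-silyl ketone 9, which K2CO3/MeOH converts into 10; this fallback makes no new compound (F0).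

**Further compounds**

F1 | step 4 | 2-[1-(2,2-dimethyl-1,3-dioxan-5-yl)ethenyl]-4,4,5,5-tetramethyl-1,3,2-dioxaborolane | C=C(B1OC(C)(C)C(C)(C)O1)C2COC(C)(C)OC2
F2 | step 4 | (4R)-4-[1-(2,2-dimethyl-1,3-dioxan-5-yl)ethenyl]oxolan-2-one | C=C(C1COC(C)(C)OC1)[C@H]2CC(=O)OC2
F3 | step 4 | (3S,4R)-4-[1-(2,2-dimethyl-1,3-dioxan-5-yl)ethenyl]-3-methyloxolan-2-one | C=C(C1COC(C)(C)OC1)[C@H]2[C@H](C)C(=O)OC2
F4 | step 4 | (2S,3R)-4-(2,2-dimethyl-1,3-dioxan-5-yl)-3-(hydroxymethyl)-N-methoxy-N,2-dimethylpent-4-enamide | OC[C@H]([C@H](C)C(=O)N(C)OC)C(=C)C1COC(C)(C)OC1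
F5 | step 4 | (2S,3R)-3-{[(tert-butyldimethylsilyl)oxy]methyl}-4-(2,2-dimethyl-1,3-dioxan-5-yl)-N-methoxy-N,2-dimethylpent-4-enamide | CC(C)(C)[Si](C)(C)OC[C@H]([C@H](C)C(=O)N(C)OC)C(=C)C1COC(C)(C)OC1
F6 | step 4 | (2S,3R)-3-{[(tert-butyldimethylsilyl)oxy]methyl}-4-(2,2-dimethyl-1,3-dioxan-5-yl)-2-methylpent-4-enal | CC(C)(C)[Si](C)(C)OC[C@H]([C@H](C)C=O)C(=C)C1COC(C)(C)OC1
F7 | step 4 | (2S,3S,4R)-3-{[(tert-butyldimethylsilyl)oxy]methyl}-4-(2,2-dimethyl-1,3-dioxan-5-yl)-2-methylcyclopentan-1-one | CC(C)(C)[Si](C)(C)OC[C@@H]1[C@H](C)C(=O)C[C@H]1C2COC(C)(C)OC2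
F8 | step 11 | bis(4-nitrobenzoate) of (1R,2R,3S,4R)-4-(2,2-dimethyl-1,3-dioxan-5-yl)-3-(hydroxymethyl)-2-methylcyclopentan-1-ol | O=C(OC[C@@H]1[C@@H](C)[C@H](OC(=O)c2ccc(cc2)[N+](=O)[O-])C[C@H]1C3COC(C)(C)OC3)c4ccc(cc4)[N+](=O)[O-]
F9 | step 11 | (1R,2R,3S,4R)-4-(2,2-dimethyl-1,3-dioxan-5-yl)-3-(hydroxymethyl)-2-methylcyclopentan-1-ol | OC[C@@H]1[C@@H](C)[C@H](O)C[C@H]1C2COC(C)(C)OC2
F0 | step 5 | none | none
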